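**Retrosynthetic overview**

1. Ring numbering used here: C1(=O), C2(OH), C3(CH3), C4(=O), C5(OH), C6(C15H31). The target is the bis-enol tautomer of a 3,6-dialkylcyclohexane-1,2,4,5-tetraone. C1–C2 is a two-carbon unit at the oxidation level of oxalic acid, and its neighbours C6 and C3 are the two α-carbons of the 1,2-dioxygenated unit C4–C5. Each of C3 and C6 therefore sits between two oxygen-bearing ring carbons, which is the retron of a Claisen condensation.
2. Key disconnection: bonds C2–C3 and C1–C6 together, giving acyclic icosane-3,4-dione 5 and diethyl oxalate 6. This twofold Claisen annulation (four carbons plus two carbons) is redox-neutral and delivers all four oxygens in place.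
3. Dione 5 comes from icos-3-yne 4 by alkyne-to-1,2-dione oxidation; 4 comes from but-1-yne 1 and 1-bromohexadecane 2 by acetylide alkylation.
4. Ring order: the only ring, the six-membered quinone ring, is formed in the last step.

Key step: step 3

Remark: the target has no stereocentre and is taken as the 2,5-dihydroxy-1,4-benzoquinone tautomer of the SMILES; either α-methylene group of 5 can be acylated first, both orders converge on the same ring, and the order written is ethyl side first.

**Step 1**
Reactants: 1 but-1-yne; 2 1-bromohexadecane
Product: 4 icos-3-yne, via lithium but-1-yn-1-ide 3 (not isolated)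
Conditions: n-BuLi, THF, −78 to 0 °C; then 2, DMPU, 0 °C to rt
Reagents that add atoms: none
Why: The terminal alkyne is lithiated quantitatively and the acetylide should displace the primary bromide by SN2 in the dipolar cosolvent (acetylide alkylation); no stereocentre is formed.

**Step 2**
Reactants: 4 icos-3-yne
Product: 5 icosane-3,4-dione
Conditions: RuO2·xH2O (2 mol %), NaIO4 (3 equiv), CCl4–MeCN–H2O, 0 °C to rt
Reagents that add atoms: sodium periodate (NaIO4), `[Na+].[O-]I(=O)(=O)=O`
Why: Catalytic RuO4, regenerated by NaIO4, should add across the dialkyl alkyne and the cyclic ruthenate should collapse to the 1,2-dione (ruthenium tetroxide oxidation of an internal alkyne to an α-diketone); the saturated chains are inert and no stereocentre is formed.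

**Step 3**
Reactants: 5 icosane-3,4-dione; 6 diethyl oxalate
Product: 9 2,5-dihydroxy-3-methyl-6-pentadecylcyclohexa-2,5-diene-1,4-dione, via ethyl 3-methyl-2,4,5-trioxohenicosanoate 7 (not isolated), via disodium quinonediolate 8 (not isolated)
Conditions: NaOEt (3 equiv), 6 (1.2 equiv), EtOH–THF, N2, slow addition of 5 at 0 °C, then 60 °C; then 2 M HCl
Reagents that add atoms: none
Why: Ethoxide reversibly enolises 5 at its ethyl-side CH2 and the enolate attacks one ester carbonyl of 6 (crossed Claisen condensation) to give triketo ester 7, held as its stabilised sodium enolate; a second deprotonation at the long-chain CH2 then lets that carbon attack the remaining ester carbonyl, and loss of ethoxide followed by double deprotonation should give the quinonediolate 8, which 2 M HCl converts into 9. The closest known reaction type is the twofold Claisen condensation of a ketone bearing two α-methylene groups with a dialkyl oxalate to a cyclic polyketone, and the ring-closing half matches the Dieckmann-type step of the alkoxide-mediated dimerisation of 2-oxo esters to 3,6-dialkyl-2,5-dihydroxy-1,4-benzoquinones. The only ring, the six-membered carbocycle, is closed by a 6-(enolendo)-exo-trig acyl substitution. No stereocentre is formed, since both newly bonded carbons are enolised into the planar quinonoid dianion. The step needs cross- over self-condensation and C- over O-acylation: 6 is non-enolisable and more electrophilic than the dione carbonyls, 5 is kept at low concentration, and every aldol, retro-Claisen and lactone-forming side path is reversible under ethoxide, whereas the doubly vinylogous carboxylate 8 is a thermodynamic sink. Regiochemistry cannot go wrong because 6 is C2-symmetric and both α-carbons of 5 end up bonded to it, in either order.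

**Compound list**

1 | but-1-yne | `CCC#C` | starting material
2 | 1-bromohexadecane | `CCCCCCCCCCCCCCCCBr` | starting material
3 | lithium but-1-yn-1-ide | `[Li]C#CCC` | intermediate
4 | icos-3-yne | `CCC#CCCCCCCCCCCCCCCCC` | intermediate
5 | icosane-3,4-dione | `CCC(=O)C(=O)CCCCCCCCCCCCCCCC` | intermediate
6 | diethyl oxalate | `CCOC(=O)C(=O)OCC` | starting material
7 | ethyl 3-methyl-2,4,5-trioxohenicosanoate (C3 configurationally labile, present as its sodium enolate) | `CCOC(=O)C(=O)C(C)C(=O)C(=O)CCCCCCCCCCCCCCCC` | intermediate
8 | disodium 2-methyl-3,6-dioxo-5-pentadecylcyclohexa-1,4-diene-1,4-diolate | `CCCCCCCCCCCCCCCC1=C([O-])C(=O)C(C)=C([O-])C1=O.[Na+].[Na+]` | intermediate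
9 | 2,5-dihydroxy-3-methyl-6-pentadecylcyclohexa-2,5-diene-1,4-dione | `CCCCCCCCCCCCCCCC1=C(O)C(=O)C(C)=C(O)C1=O` | target

**Total step count:** 3
**Longest linear sequence:** 3 steps (1 or 2 → 4 → 5 → 9)

**Steps most likely to fail**

1. Step 3. Self-aldol condensation of the enolisable 1,2-dione may compete with acylation, or the sequence may stop after the first acylation through O-acylation (lactonisation) instead of carbocyclisation. The fallback sets out from 5 and comes back at 9. Dione 5 is silylated with TMSOTf and Et3N in CH2Cl2 at 0 °C to (2Z,4Z)-3,4-bis(trimethylsilyloxy)icosa-2,4-diene F1. F1 is then treated with oxalyl chloride and catalytic TMSOTf in CH2Cl2 from −78 °C to rt. This twofold Mukaiyama-type C-acylation runs under non-basic conditions in which neither a free enolate nor the free dione is present, and aqueous work-up should give 9 directly.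

2. Step 2. Over-oxidation may cleave the C3–C4 bond to carboxylic acids. The fallback sets out from 4 and comes back at 5. Alkyne 4 is semihydrogenated (H2, Pd/CaCO3 poisoned with Pb(OAc)2, quinoline, hexane) to (Z)-icos-3-ene F2. Syn-dihydroxylation (OsO4 cat., NMO, acetone–H2O) then gives racemic (3R,4S)-icosane-3,4-diol F3. Twofold Swern oxidation (oxalyl chloride, DMSO, Et3N, CH2Cl2, −78 °C) should give 5. The oxygens are thus installed at the alcohol level and raised to the dione by an oxidant that does not cleave the C3–C4 bond.

3. Step 1. Alkylation may stay incomplete through evaporative loss of the alkyne and base-induced elimination of the bromide. The fallback sets out from 2 and comes back at 4. Bromide 2 is treated with lithium acetylide–ethylenediamine complex (LiC≡CH·H2NCH2CH2NH2) in DMSO at rt, conditions under which substitution at primary bromides dominates, to give octadec-1-yne F4. F4 is lithiated (n-BuLi, THF, −78 °C) and ethylated with iodoethane in THF–DMPU to 4. The chain is thereby assembled from the other end, with a non-volatile alkyne and a small, reactive electrophile.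

**Further compounds**

F1 | step 3 | (2Z,4Z)-3,4-bis(trimethylsilyloxy)icosa-2,4-diene | `C/C=C(\O[Si](C)(C)C)/C(O[Si](C)(C)C)=C/CCCCCCCCCCCCCCC`
F2 | step 2 | (Z)-icos-3-ene | `CC/C=C\CCCCCCCCCCCCCCCC`
F3 | step 2 | (3R,4S)-icosane-3,4-diol (racemate, one enantiomer drawn) | `CC[C@@H](O)[C@@H](O)CCCCCCCCCCCCCCCC`
F4 | step 1 | octadec-1-yne | `C#CCCCCCCCCCCCCCCCC`
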